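**Strategy.** Everything rests on opening ring C at O1–C2 and C4–C4a, which separates a ferulic acid-derived cinnamoyl unit from a ring A phenol that already carries the C10 side chain. The key step exploits that O1 lies para to C6: a 4-alkyl-3,5-bis(silyloxy)phenol has one free oxygen and two equivalent ortho carbons, so only the 6-substituted flavanone can form. In one telescoped operation the ortho-lithiated phenoxide is C-acylated by a cinnamoyl Weinreb amide (C4–C4a) and the 2'-hydroxychalcone so released is closed at oxygen by a chiral bifunctional thiourea (O1–C2), which sets C2. The precursors are an ortho-iodophenol and an acyclic enamide.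

Key step: step 10

Remark: the pseudoenantiomer of the thiourea in step 10 is chosen to deliver the (2S) configuration.

**Step 1**
Reactants: 1 geranyl acetate
Product: 2 6,7-epoxygeranyl acetate (racemic)
Conditions: mCPBA (1.05 equiv), NaHCO3, CH2Cl2, 0 °C
Reagents that add atoms: 3-chloroperoxybenzoic acid (mCPBA), OOC(=O)c1cccc(Cl)c1
Why: Prilezhaev epoxidation should select the distal, more electron-rich trisubstituted alkene because the 2,3-alkene is deactivated by the allylic acetoxy group, and the racemic epoxide stereocentre is erased in step 2.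

**Step 2**
Reactants: 2 6,7-epoxygeranyl acetate
Product: 4 (2E,5E)-7-hydroxy-3,7-dimethylocta-2,5-dien-1-yl acetate, via hydroxy selenide 3 (not isolated)
Conditions: (PhSe)2 (0.55 equiv), NaBH4 (1.2 equiv), EtOH, 25 °C; then 30% H2O2, THF, 0 → 25 °C
Reagents that add atoms: diphenyl diselenide, c1ccc([Se][Se]c2ccccc2)cc1 (phenylselanyl group of intermediate 3 only)
Why: In this Sharpless epoxide-to-allylic-alcohol transposition, benzeneselenolate opens the epoxide at the less hindered secondary carbon and the selenoxide undergoes syn-elimination towards C5, the only side bearing hydrogen, which should give the (E)-alkene and the tertiary alcohol.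

**Step 3**
Reactants: 4 (2E,5E)-7-hydroxy-3,7-dimethylocta-2,5-dien-1-yl acetate
Product: 5 (2E,5E)-3,7-dimethyl-7-(triethylsilyloxy)octa-2,5-dien-1-yl acetate
Conditions: TESOTf (1.3 equiv), 2,6-lutidine, CH2Cl2, −78 → 0 °C
Reagents that add atoms: triethylsilyl triflate, CC[Si](CC)(CC)OS(=O)(=O)C(F)(F)F
Why: Silylation with a silyl triflate masks the hindered tertiary allylic alcohol for the organometallic steps, so that neither zinc nor lithium reagents meet a free hydroxyl.

**Step 4**
Reactants: 6 2-bromoresorcinol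
Product: 7 2-bromo-1,3-bis(tert-butyldimethylsilyloxy)benzene
Conditions: TBSCl (2.4 equiv), imidazole, DMF, 25 °C
Reagents that add atoms: tert-butyldimethylsilyl chloride, CC(C)(C)[Si](C)(C)Cl
Why: Silyl ether formation protects the two oxygens that flank the future side chain (later O5 and O7) with groups that can be removed by fluoride at the end.

**Step 5**
Reactants: 7 2-bromo-1,3-bis(tert-butyldimethylsilyloxy)benzene
Product: 9 4-bromo-3,5-bis(tert-butyldimethylsilyloxy)phenol, via aryl pinacol boronate 8 (not isolated)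
Conditions: [Ir(OMe)(cod)]2 (1.5 mol %), 4,4'-di-tert-butyl-2,2'-bipyridine (3 mol %), B2pin2 (0.8 equiv), THF, 80 °C; then aq. KHSO5 (Oxone), acetone, 25 °C
Reagents that add atoms: bis(pinacolato)diboron, CC1(C)OB(OC1(C)C)B1OC(C)(C)C(C)(C)O1 (boronate of 8); potassium peroxymonosulfate, [K+].[O-]S(=O)(=O)OO (phenol oxygen of 9)
Why: Sterically controlled iridium-catalysed aromatic C–H borylation should occur at the only C–H without an ortho substituent, and oxidation of the C–B bond in the same flask installs the unique phenol oxygen (later O1) para to the bromide without any statistical protection.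

**Step 6**
Reactants: 9 4-bromo-3,5-bis(tert-butyldimethylsilyloxy)phenol (1.3 equiv) and 5 (2E,5E)-3,7-dimethyl-7-(triethylsilyloxy)octa-2,5-dien-1-yl acetate
Product: 12 3,5-bis(tert-butyldimethylsilyloxy)-4-[(2E,5E)-3,7-dimethyl-7-(triethylsilyloxy)octa-2,5-dien-1-yl]phenol, via dilithio phenoxide 10 (not isolated), via arylzinc chloride 11 (not isolated)
Conditions: MeLi (1.0 equiv), THF, −78 °C; t-BuLi (2.0 equiv), −78 °C; ZnCl2 (2.2 equiv), −78 → 0 °C; then 5, Pd(PPh3)4 (5 mol %), THF, 25 °C; aq. NH4Cl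
Reagents that add atoms: methyllithium, [Li]C, and tert-butyllithium, [Li]C(C)(C)C (lithium of 10 only); zinc chloride, Cl[Zn]Cl (ZnCl groups of 11 only)
Why: Bromine–lithium exchange on the lithium phenoxide, transmetalation to zinc and palladium-catalysed cross-coupling of the arylzinc with the allylic acetate (Negishi-type allyl–aryl coupling) should join the arene to the unsubstituted allyl terminus with retention of the (E)-alkene, while any O-allylation of the zinc phenoxide is reversible under the palladium catalyst.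

**Step 7**
Reactants: 12 3,5-bis(tert-butyldimethylsilyloxy)-4-[(2E,5E)-3,7-dimethyl-7-(triethylsilyloxy)octa-2,5-dien-1-yl]phenol
Product: 13 3,5-bis(tert-butyldimethylsilyloxy)-4-[(2E,5E)-3,7-dimethyl-7-(triethylsilyloxy)octa-2,5-dien-1-yl]-2-iodophenol
Conditions: NIS (1.0 equiv), CH2Cl2, −20 °C, dark
Reagents that add atoms: N-iodosuccinimide, O=C1CCC(=O)N1I
Why: Electrophilic aromatic iodination of the strongly activated phenol should be much faster than attack on the alkenes, and the two positions ortho to the hydroxyl are equivalent, so mono-iodination gives a single product.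

**Step 8**
Reactants: 14 ferulic acid
Product: 15 (E)-3-(4-hydroxy-3-methoxyphenyl)-N-methoxy-N-methylprop-2-enamide
Conditions: MeNH(OMe)·HCl, EDC·HCl, HOBt, iPr2NEt, CH2Cl2/DMF, 0 → 25 °C
Reagents that add atoms: N,O-dimethylhydroxylamine hydrochloride, CNOC.Cl
Why: Carbodiimide-mediated amide coupling through the hydroxybenzotriazole ester converts the acid into the Weinreb amide without touching the (E)-alkene or the free phenol.

**Step 9**
Reactants: 15 (E)-3-(4-hydroxy-3-methoxyphenyl)-N-methoxy-N-methylprop-2-enamide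
Product: 16 (E)-3-[4-(tert-butyldimethylsilyloxy)-3-methoxyphenyl]-N-methoxy-N-methylprop-2-enamide
Conditions: TBSCl (1.2 equiv), imidazole, DMF, 25 °C
Reagents that add atoms: tert-butyldimethylsilyl chloride, CC(C)(C)[Si](C)(C)Cl
Why: Silyl ether formation removes the acidic phenol proton before the aryllithium step and blocks quinone methide formation at the later C2 stereocentre.

**Step 10**
Reactants: 13 3,5-bis(tert-butyldimethylsilyloxy)-4-[(2E,5E)-3,7-dimethyl-7-(triethylsilyloxy)octa-2,5-dien-1-yl]-2-iodophenol and 16 (E)-3-[4-(tert-butyldimethylsilyloxy)-3-methoxyphenyl]-N-methoxy-N-methylprop-2-enamide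
Product: 19 (2S)-5,7-bis(tert-butyldimethylsilyloxy)-2-[4-(tert-butyldimethylsilyloxy)-3-methoxyphenyl]-6-[(2E,5E)-3,7-dimethyl-7-(triethylsilyloxy)octa-2,5-dien-1-yl]chroman-4-one, via dilithio phenoxide 17 (not isolated), via 2'-hydroxychalcone 18 (not isolated)
Conditions: MeLi (1.0 equiv), THF, −78 °C; t-BuLi (2.0 equiv), −78 °C; 16 (1.2 equiv), −78 → −40 °C; AcOH (4 equiv), −78 °C; filtration through a short silica pad with toluene to remove lithium salts; then 1-[3,5-bis(trifluoromethyl)phenyl]-3-(6'-methoxycinchonan-9-yl)thiourea (10 mol %; 9-epi-quinine or 9-epi-quinidine series, as required for (2S)-19), toluene, 25 °C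
Reagents that add atoms: methyllithium, [Li]C, and tert-butyllithium, [Li]C(C)(C)C (lithium of intermediate 17 only)
Why: Iodine–lithium exchange on the lithium phenoxide gives the C,O-dilithio species 17, whose aryl carbanion adds 1,2 to the Weinreb amide and, on acidification of the chelated adduct, releases 2'-hydroxychalcone 18, so the C4–C4a bond forms at the only metalated carbon; the closest known reaction types are chalcone synthesis from aryllithiums and cinnamoyl Weinreb amides and the cinchona-thiourea-catalysed oxa-Michael cyclisation of 2'-hydroxychalcones to flavanones. Ring C then closes by 6-endo-trig conjugate addition of the 2'-phenol oxygen to the β-carbon, which forms O1–C2. The C2 stereocentre is controlled by the catalyst: the thiourea binds the enone carbonyl, the quinuclidine nitrogen activates the phenol, and the resulting ion pair should expose one face of the β-carbon. Regiochemistry needs no control, because the only free oxygen of ring A lies para to the side chain and the two silylated oxygens cannot add, so only the 6-substituted flavanone can form. The 6'-silyloxy group twists the aryl ketone out of the plane of ring A, which should raise the electrophilicity of the enone towards the catalyst-bound phenol; the reaction is stopped at full conversion so that reversible ring opening does not erode the enantiomeric purity.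

**Step 11**
Reactants: 19 (2S)-5,7-bis(tert-butyldimethylsilyloxy)-2-[4-(tert-butyldimethylsilyloxy)-3-methoxyphenyl]-6-[(2E,5E)-3,7-dimethyl-7-(triethylsilyloxy)octa-2,5-dien-1-yl]chroman-4-one
Product: 20 Tomentodiplacone B
Conditions: HF·pyridine, pyridine, THF, 0 → 25 °C
Reagents that add atoms: none
Why: Fluoride-mediated cleavage of the three aryl silyl ethers and the tertiary silyl ether under pyridine-buffered, non-basic conditions generates no phenoxide, so retro-oxa-Michael racemisation at C2 and ionisation of the tertiary allylic alcohol should both be avoided.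

**Compound list**

1 | geranyl acetate, (2E)-3,7-dimethylocta-2,6-dien-1-yl acetate | CC(=O)OC/C=C(\C)CCC=C(C)C | starting material
2 | 6,7-epoxygeranyl acetate, (2E)-5-(3,3-dimethyloxiran-2-yl)-3-methylpent-2-en-1-yl acetate (racemic) | CC(=O)OC/C=C(\C)CCC1OC1(C)C | intermediate
3 | (2E)-7-hydroxy-3,7-dimethyl-6-(phenylselanyl)oct-2-en-1-yl acetate (racemic, not isolated) | CC(=O)OC/C=C(\C)CCC([Se]c1ccccc1)C(C)(C)O | intermediate
4 | (2E,5E)-7-hydroxy-3,7-dimethylocta-2,5-dien-1-yl acetate | CC(=O)OC/C=C(\C)C/C=C/C(C)(C)O | intermediate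
5 | (2E,5E)-3,7-dimethyl-7-(triethylsilyloxy)octa-2,5-dien-1-yl acetate | CC(=O)OC/C=C(\C)C/C=C/C(C)(C)O[Si](CC)(CC)CC | intermediate
6 | 2-bromoresorcinol (2-bromobenzene-1,3-diol) | Oc1cccc(O)c1Br | starting material
7 | 2-bromo-1,3-bis(tert-butyldimethylsilyloxy)benzene | CC(C)(C)[Si](C)(C)Oc1cccc(O[Si](C)(C)C(C)(C)C)c1Br | intermediate
8 | 2-[4-bromo-3,5-bis(tert-butyldimethylsilyloxy)phenyl]-4,4,5,5-tetramethyl-1,3,2-dioxaborolane (not isolated) | CC(C)(C)[Si](C)(C)Oc1cc(B2OC(C)(C)C(C)(C)O2)cc(O[Si](C)(C)C(C)(C)C)c1Br | intermediate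
9 | 4-bromo-3,5-bis(tert-butyldimethylsilyloxy)phenol | CC(C)(C)[Si](C)(C)Oc1cc(O)cc(O[Si](C)(C)C(C)(C)C)c1Br | intermediate
10 | lithium 4-lithio-3,5-bis(tert-butyldimethylsilyloxy)phenoxide (not isolated) | [Li]Oc1cc(O[Si](C)(C)C(C)(C)C)c([Li])c(O[Si](C)(C)C(C)(C)C)c1 | intermediate
11 | chlorozinc 4-(chlorozincio)-3,5-bis(tert-butyldimethylsilyloxy)phenoxide (not isolated) | Cl[Zn]Oc1cc(O[Si](C)(C)C(C)(C)C)c([Zn]Cl)c(O[Si](C)(C)C(C)(C)C)c1 | intermediate
12 | 3,5-bis(tert-butyldimethylsilyloxy)-4-[(2E,5E)-3,7-dimethyl-7-(triethylsilyloxy)octa-2,5-dien-1-yl]phenol | Oc1cc(O[Si](C)(C)C(C)(C)C)c(C/C=C(\C)C/C=C/C(C)(C)O[Si](CC)(CC)CC)c(O[Si](C)(C)C(C)(C)C)c1 | intermediate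
13 | 3,5-bis(tert-butyldimethylsilyloxy)-4-[(2E,5E)-3,7-dimethyl-7-(triethylsilyloxy)octa-2,5-dien-1-yl]-2-iodophenol | Oc1cc(O[Si](C)(C)C(C)(C)C)c(C/C=C(\C)C/C=C/C(C)(C)O[Si](CC)(CC)CC)c(O[Si](C)(C)C(C)(C)C)c1I | intermediate
14 | ferulic acid, (E)-3-(4-hydroxy-3-methoxyphenyl)prop-2-enoic acid | COc1cc(/C=C/C(=O)O)ccc1O | starting material
15 | (E)-3-(4-hydroxy-3-methoxyphenyl)-N-methoxy-N-methylprop-2-enamide | COc1cc(/C=C/C(=O)N(C)OC)ccc1O | intermediate
16 | (E)-3-[4-(tert-butyldimethylsilyloxy)-3-methoxyphenyl]-N-methoxy-N-methylprop-2-enamide | COc1cc(/C=C/C(=O)N(C)OC)ccc1O[Si](C)(C)C(C)(C)C | intermediate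
17 | lithium 2-lithio-3,5-bis(tert-butyldimethylsilyloxy)-4-[(2E,5E)-3,7-dimethyl-7-(triethylsilyloxy)octa-2,5-dien-1-yl]phenoxide (not isolated) | [Li]Oc1cc(O[Si](C)(C)C(C)(C)C)c(C/C=C(\C)C/C=C/C(C)(C)O[Si](CC)(CC)CC)c(O[Si](C)(C)C(C)(C)C)c1[Li] | intermediate
18 | (E)-1-{4,6-bis(tert-butyldimethylsilyloxy)-5-[(2E,5E)-3,7-dimethyl-7-(triethylsilyloxy)octa-2,5-dien-1-yl]-2-hydroxyphenyl}-3-[4-(tert-butyldimethylsilyloxy)-3-methoxyphenyl]prop-2-en-1-one (not isolated) | COc1cc(/C=C/C(=O)c2c(O)cc(O[Si](C)(C)C(C)(C)C)c(C/C=C(\C)C/C=C/C(C)(C)O[Si](CC)(CC)CC)c2O[Si](C)(C)C(C)(C)C)ccc1O[Si](C)(C)C(C)(C)C | intermediate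
19 | (2S)-5,7-bis(tert-butyldimethylsilyloxy)-2-[4-(tert-butyldimethylsilyloxy)-3-methoxyphenyl]-6-[(2E,5E)-3,7-dimethyl-7-(triethylsilyloxy)octa-2,5-dien-1-yl]chroman-4-one | COc1cc([C@@H]2CC(=O)c3c(cc(O[Si](C)(C)C(C)(C)C)c(C/C=C(\C)C/C=C/C(C)(C)O[Si](CC)(CC)CC)c3O[Si](C)(C)C(C)(C)C)O2)ccc1O[Si](C)(C)C(C)(C)C | intermediate
20 | Tomentodiplacone B, (2S)-5,7-dihydroxy-2-(4-hydroxy-3-methoxyphenyl)-6-[(2E,5E)-7-hydroxy-3,7-dimethylocta-2,5-dien-1-yl]chroman-4-one | COc1cc([C@@H]2CC(=O)c3c(cc(O)c(C/C=C(\C)C/C=C/C(C)(C)O)c3O)O2)ccc1O | target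

**Total step count:** 11
**Longest linear sequence:** 7 steps (steps 1, 2, 3, 6, 7, 10, 11)

**Steps most likely to fail**

Step 10. The oxa-Michael stage may turn over slowly or with incomplete facial control, and reversible ring opening under the amine catalyst may erode the enantiomeric purity. At the lithium stage, silyl migration from oxygen to the lithiated carbon or conjugate addition to the enamide may compete with acylation. Fallback: the acylation stage is worked up and chalcone 18 is isolated. DBU (0.2 equiv) in toluene closes it without stereocontrol to the racemic protected flavanone F1. A kinetic resolution by asymmetric transfer hydrogenation with RuCl(p-cymene)[(R,R)-TsDPEN] and HCO2H/Et3N in EtOAc at 25 °C, stopped near half conversion, should reduce the (2R)-ketone to the cis-flavan-4-ol F2 and leave the (2S)-ketone. The fallback sets out from 18 and comes back to the route at 19.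

Step 6. Transmetalation of the doubly ortho-silyloxylated, phenoxide-bearing arylzinc to the allylpalladium complex may be slow. Silyl migration to the lithiated carbon may occur before zincation, and the phenoxide may be allylated at oxygen. Fallback: the coupling is run before the phenol oxygen exists. From 7, bromine–lithium exchange (t-BuLi, THF, −78 °C) gives 2,6-bis(tert-butyldimethylsilyloxy)phenyllithium F3, and ZnCl2 gives the arylzinc chloride F4. Coupling with 5 under Pd(PPh3)4 gives the 2-alkyl-1,3-bis(silyloxy)benzene F5. Iridium-catalysed borylation at the only unhindered C–H ([Ir(OMe)(cod)]2, 4,4'-di-tert-butyl-2,2'-bipyridine, B2pin2) gives the aryl boronate F6. Oxidation with NaBO3·4H2O in THF/H2O, which spares the alkenes, comes back to the route at 12.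

Step 7. Over-iodination of the doubly activated ring and iodonium capture at the trisubstituted alkene may compete with the single ortho-iodination. Fallback: the halogen is avoided altogether by an oxygen-to-carbon acyl shift. From 12 and 14, ferulic acid 14 is silylated twice (TBSCl, imidazole, DMF) to the silyl ester F7, and the silyl ester is cleaved selectively (AcOH, THF/H2O) to the acid F8. DCC/DMAP esterification of 12 with F8 gives the aryl cinnamate F9. Photo-Fries rearrangement (hν 300 nm, MeCN) should move the acyl group to the ortho carbon, the para position being blocked by the side chain. This comes back to the route at chalcone 18, which enters the cyclisation stage of step 10.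

**Further compounds**

F1 | step 10 | racemic 5,7-bis(tert-butyldimethylsilyloxy)-2-[4-(tert-butyldimethylsilyloxy)-3-methoxyphenyl]-6-[(2E,5E)-3,7-dimethyl-7-(triethylsilyloxy)octa-2,5-dien-1-yl]chroman-4-one | COc1cc(C2CC(=O)c3c(cc(O[Si](C)(C)C(C)(C)C)c(C/C=C(\C)C/C=C/C(C)(C)O[Si](CC)(CC)CC)c3O[Si](C)(C)C(C)(C)C)O2)ccc1O[Si](C)(C)C(C)(C)C
F2 | step 10 | (2R,4R)-5,7-bis(tert-butyldimethylsilyloxy)-2-[4-(tert-butyldimethylsilyloxy)-3-methoxyphenyl]-6-[(2E,5E)-3,7-dimethyl-7-(triethylsilyloxy)octa-2,5-dien-1-yl]chroman-4-ol | COc1cc([C@H]2C[C@@H](O)c3c(cc(O[Si](C)(C)C(C)(C)C)c(C/C=C(\C)C/C=C/C(C)(C)O[Si](CC)(CC)CC)c3O[Si](C)(C)C(C)(C)C)O2)ccc1O[Si](C)(C)C(C)(C)C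
F3 | step 6 | 2,6-bis(tert-butyldimethylsilyloxy)phenyllithium | CC(C)(C)[Si](C)(C)Oc1cccc(O[Si](C)(C)C(C)(C)C)c1[Li]
F4 | step 6 | [2,6-bis(tert-butyldimethylsilyloxy)phenyl]zinc chloride | CC(C)(C)[Si](C)(C)Oc1cccc(O[Si](C)(C)C(C)(C)C)c1[Zn]Cl
F5 | step 6 | 1,3-bis(tert-butyldimethylsilyloxy)-2-[(2E,5E)-3,7-dimethyl-7-(triethylsilyloxy)octa-2,5-dien-1-yl]benzene | CC(C)(C)[Si](C)(C)Oc1cccc(O[Si](C)(C)C(C)(C)C)c1C/C=C(\C)C/C=C/C(C)(C)O[Si](CC)(CC)CC
F6 | step 6 | 2-{3,5-bis(tert-butyldimethylsilyloxy)-4-[(2E,5E)-3,7-dimethyl-7-(triethylsilyloxy)octa-2,5-dien-1-yl]phenyl}-4,4,5,5-tetramethyl-1,3,2-dioxaborolane | CC(C)(C)[Si](C)(C)Oc1cc(B2OC(C)(C)C(C)(C)O2)cc(O[Si](C)(C)C(C)(C)C)c1C/C=C(\C)C/C=C/C(C)(C)O[Si](CC)(CC)CC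
F7 | step 7 | tert-butyldimethylsilyl (E)-3-[4-(tert-butyldimethylsilyloxy)-3-methoxyphenyl]prop-2-enoate | COc1cc(/C=C/C(=O)O[Si](C)(C)C(C)(C)C)ccc1O[Si](C)(C)C(C)(C)C
F8 | step 7 | (E)-3-[4-(tert-butyldimethylsilyloxy)-3-methoxyphenyl]prop-2-enoic acid | COc1cc(/C=C/C(=O)O)ccc1O[Si](C)(C)C(C)(C)C
F9 | step 7 | 3,5-bis(tert-butyldimethylsilyloxy)-4-[(2E,5E)-3,7-dimethyl-7-(triethylsilyloxy)octa-2,5-dien-1-yl]phenyl (E)-3-[4-(tert-butyldimethylsilyloxy)-3-methoxyphenyl]prop-2-enoate | COc1cc(/C=C/C(=O)Oc2cc(O[Si](C)(C)C(C)(C)C)c(C/C=C(\C)C/C=C/C(C)(C)O[Si](CC)(CC)CC)c(O[Si](C)(C)C(C)(C)C)c2)ccc1O[Si](C)(C)C(C)(C)C
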